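The diarylmethane is disconnected inside ring B: C1 and C6 come from an aryl ethynyl ketone, C2–C5 from a 2,3-bis(silyloxy)butadiene. One thermal Diels–Alder reaction forms C1–C2 and C5–C6, closes ring B and installs the C3 and C4 oxygens as an enediol bis(silyl ether) at the oxidation level of a dihydrocatechol. It exploits the fact that ring B bears no hydrogen (C1 CH2, C2, C5, C6 Br, C3, C4 OH), so a symmetric diene suffices and the three carbons left as C–H are brominated later without any regiochemical choice. The precursor is the ynone that carries ring A complete, as its 2,5-dibromo-3,4-dimethyl ether, on the future CH2 carbon.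

Key step: step 6

Remark on the chemistry: the target is achiral; compounds 4, 7 and 14 are formed racemic and their stereocentres are removed in the operation that follows.

Step 1
Reactants: 1 veratrole (1,2-dimethoxybenzene)
Product: 3 1,4-dibromo-2,3-dimethoxybenzene, via 3,6-dilithioveratrole 2 (not isolated)
Conditions: n-BuLi (3 equiv), TMEDA (3 equiv), Et2O, 0 °C → reflux; then BrCl2C–CCl2Br (2.5 equiv), −78 °C → rt
Reagents that add atoms: 1,2-dibromo-1,1,2,2-tetrachloroethane, BrC(Cl)(Cl)C(Cl)(Cl)Br
Why: Double directed ortho-metalation puts lithium next to each methoxy group (C3 and C6), and bromine transfer from the polyhaloethane should then give the 3,6-dibromide, a pattern that electrophilic bromination of veratrole (4,5-selective) cannot deliver.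

Step 2
Reactants: 3 1,4-dibromo-2,3-dimethoxybenzene
Product: 5 2,5-dibromo-3,4-dimethoxybenzaldehyde, via aryl(chloro)methyl methyl ether 4 (not isolated)
Conditions: Cl2CHOMe (2 equiv), TiCl4 (2.2 equiv), CH2Cl2, 0 °C → rt; then H2O
Reagents that add atoms: dichloromethyl methyl ether, COC(Cl)Cl; water, O
Why: Rieche formylation, in which the two ring hydrogens of 3 are equivalent by symmetry and each lies para to a methoxy group, so only one aldehyde can form after hydrolysis of the chloro ether.

Step 3
Reactants: 5 2,5-dibromo-3,4-dimethoxybenzaldehyde; 6 ethynylmagnesium bromide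
Product: 7 1-(2,5-dibromo-3,4-dimethoxyphenyl)prop-2-yn-1-ol (racemic)
Conditions: THF, 0 °C; then H2O
Reagents that add atoms: none
Why: Grignard 1,2-addition of an alkynylmagnesium halide to an aldehyde, which does not exchange with aryl bromides at 0 °C; the carbinol centre is formed racemic without control because step 4 removes it.

Step 4
Reactants: 7 1-(2,5-dibromo-3,4-dimethoxyphenyl)prop-2-yn-1-ol
Product: 8 1-(2,5-dibromo-3,4-dimethoxyphenyl)prop-2-yn-1-one
Conditions: MnO2 (activated, 10 equiv), CH2Cl2, rt
Reagents that add atoms: none
Why: MnO2 oxidation of a doubly activated (benzylic and propargylic) alcohol, whose neutral heterogeneous conditions should spare the base- and nucleophile-sensitive terminal ynone.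

Step 5
Reactants: 9 biacetyl (butane-2,3-dione)
Product: 10 2,3-bis(trimethylsilyloxy)buta-1,3-diene
Conditions: Me3SiOTf (2.2 equiv), Et3N (2.5 equiv), Et2O, 0 °C → rt; filter, distil
Reagents that add atoms: trimethylsilyl trifluoromethanesulfonate, C[Si](C)(C)OS(=O)(=O)C(F)(F)F
Why: Soft enolisation and O-silylation of both carbonyl groups (silyl enol ether formation), which can only occur toward the two methyl groups and so gives the 2,3-dioxygenated diene.

Step 6
Reactants: 8 1-(2,5-dibromo-3,4-dimethoxyphenyl)prop-2-yn-1-one; 10 2,3-bis(trimethylsilyloxy)buta-1,3-diene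
Product: 11 [4,5-bis(trimethylsilyloxy)cyclohexa-1,4-dien-1-yl](2,5-dibromo-3,4-dimethoxyphenyl)methanone
Conditions: 10 (2.5 equiv), BHT (cat.), toluene, 100 °C, sealed tube, Ar, base-washed glass; excess 10 removed under vacuum, crude 11 used directly
Reagents that add atoms: none
Why: A concerted, thermally allowed [4+2] cycloaddition of normal electron demand joins the two CH2 termini of the electron-rich diene 10 (future C2 and C5 of ring B) to the two alkyne carbons of the carbonyl-activated dienophile 8 (future C1 and C6). The closest known reaction type is the Diels–Alder reaction of 2,3-bis(trimethylsilyloxy)butadiene with acetylenic esters and ketones, whose 1,4-cyclohexadiene adducts are oxidised to catechols. Ring B is closed as a six-membered carbocycle in an intermolecular cycloaddition mode, both σ-bonds (C1–C2 and C5–C6) being made in the same step. No stereocentre is formed, because every ring carbon of the adduct is either sp2 or a CH2 group. The step needs periselectivity for cycloaddition over Mukaiyama–Michael addition of a silyl enol ether terminus to the ynone and over ynone oligomerisation, which should be secured by the absence of any Lewis or Brønsted acid, the radical inhibitor and the excess of diene; regioselectivity is not an issue because the diene is C2-symmetric, and a second addition is not expected because the trisubstituted enone of 11 is a far weaker dienophile than the ynone.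

Step 7
Reactants: 11 [4,5-bis(trimethylsilyloxy)cyclohexa-1,4-dien-1-yl](2,5-dibromo-3,4-dimethoxyphenyl)methanone
Product: 13 (2,5-dibromo-3,4-dimethoxyphenyl)(3,4-dihydroxyphenyl)methanone, via cyclohex-4-ene-1,2-dione 12 (not isolated)
Conditions: Br2 (1.0 equiv, slow addition), CH2Cl2, −78 °C → rt; evaporate; SiO2
Reagents that add atoms: none
Why: Bromine oxidation of an enediol bis(silyl ether) to the 1,2-diketone with loss of two Me3SiBr (the standard oxidation of acyloin bis-silyl ethers); dione 12 is a keto tautomer of the catechol and should aromatise by double enolisation, while one equivalent of bromine at low temperature should not touch the ketone-deactivated aromatic rings.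

Step 8
Reactants: 13 (2,5-dibromo-3,4-dimethoxyphenyl)(3,4-dihydroxyphenyl)methanone
Product: 15 4-[(2,5-dibromo-3,4-dimethoxyphenyl)methyl]benzene-1,2-diol, via diarylmethanol 14 (not isolated)
Conditions: Et3SiH (3 equiv), CF3CO2H, CH2Cl2, 0 °C → rt
Reagents that add atoms: none
Why: Ionic hydrogenation of a diaryl ketone, in which the protonated carbonyl and then the benzhydryl cation (stabilised by the para-hydroxyl of ring B and the para-methoxy of ring A) each accept hydride from the silane; it is placed before the bromination of ring B so that the carbonyl still has only one ortho substituent.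

Step 9
Reactants: 15 4-[(2,5-dibromo-3,4-dimethoxyphenyl)methyl]benzene-1,2-diol
Product: 16 3,4,6-tribromo-5-[(2,5-dibromo-3,4-dimethoxyphenyl)methyl]benzene-1,2-diol
Conditions: Br2 (3.05 equiv), AcOH–CH2Cl2, 0 °C → rt, dark; aq. NaHSO3
Reagents that add atoms: bromine, BrBr
Why: Electrophilic aromatic bromination, in which the three C–H positions of the free catechol ring B (C2, C5, C6) are all ortho or para to a hydroxyl and are to be filled completely, while the single C–H of ring A sits on a dibrominated dimethyl ether ring with twisted methoxy groups and should react far more slowly with stoichiometric bromine.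

Step 10
Reactants: 16 3,4,6-tribromo-5-[(2,5-dibromo-3,4-dimethoxyphenyl)methyl]benzene-1,2-diol
Product: 17 3,4,6-tribromo-5-[(2,5-dibromo-3,4-dihydroxyphenyl)methyl]benzene-1,2-diol (target)
Conditions: BBr3 (6 equiv), CH2Cl2, −78 °C → rt; then H2O
Reagents that add atoms: none
Why: BBr3 cleavage of aryl methyl ethers (Lewis acid complexation, then SN2 attack of bromide on methyl), which should leave the aryl bromides and the diarylmethane untouched.

Compound list
1 | veratrole (1,2-dimethoxybenzene) | COc1ccccc1OC | starting material
2 | 3,6-dilithioveratrole | [Li]c1ccc([Li])c(OC)c1OC | intermediate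
3 | 1,4-dibromo-2,3-dimethoxybenzene | COc1c(Br)ccc(Br)c1OC | intermediate
4 | 1,4-dibromo-5-[chloro(methoxy)methyl]-2,3-dimethoxybenzene (racemic) | COC(Cl)c1cc(Br)c(OC)c(OC)c1Br | intermediate
5 | 2,5-dibromo-3,4-dimethoxybenzaldehyde | COc1c(Br)cc(C=O)c(Br)c1OC | intermediate
6 | ethynylmagnesium bromide | C#C[Mg]Br | starting material
7 | 1-(2,5-dibromo-3,4-dimethoxyphenyl)prop-2-yn-1-ol (racemic) | COc1c(Br)cc(C(O)C#C)c(Br)c1OC | intermediate
8 | 1-(2,5-dibromo-3,4-dimethoxyphenyl)prop-2-yn-1-one | COc1c(Br)cc(C(=O)C#C)c(Br)c1OC | intermediate
9 | biacetyl (butane-2,3-dione) | CC(=O)C(C)=O | starting material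
10 | 2,3-bis(trimethylsilyloxy)buta-1,3-diene | C=C(O[Si](C)(C)C)C(=C)O[Si](C)(C)C | intermediate
11 | [4,5-bis(trimethylsilyloxy)cyclohexa-1,4-dien-1-yl](2,5-dibromo-3,4-dimethoxyphenyl)methanone | COc1c(Br)cc(C(=O)C2=CCC(O[Si](C)(C)C)=C(O[Si](C)(C)C)C2)c(Br)c1OC | intermediate
12 | 4-(2,5-dibromo-3,4-dimethoxybenzoyl)cyclohex-4-ene-1,2-dione | COc1c(Br)cc(C(=O)C2=CCC(=O)C(=O)C2)c(Br)c1OC | intermediate
13 | (2,5-dibromo-3,4-dimethoxyphenyl)(3,4-dihydroxyphenyl)methanone | COc1c(Br)cc(C(=O)c2ccc(O)c(O)c2)c(Br)c1OC | intermediate
14 | (2,5-dibromo-3,4-dimethoxyphenyl)(3,4-dihydroxyphenyl)methanol (racemic) | COc1c(Br)cc(C(O)c2ccc(O)c(O)c2)c(Br)c1OC | intermediate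
15 | 4-[(2,5-dibromo-3,4-dimethoxyphenyl)methyl]benzene-1,2-diol | COc1c(Br)cc(Cc2ccc(O)c(O)c2)c(Br)c1OC | intermediate
16 | 3,4,6-tribromo-5-[(2,5-dibromo-3,4-dimethoxyphenyl)methyl]benzene-1,2-diol | COc1c(Br)cc(Cc2c(Br)c(O)c(O)c(Br)c2Br)c(Br)c1OC | intermediate
17 | 3,4,6-tribromo-5-[(2,5-dibromo-3,4-dihydroxyphenyl)methyl]benzene-1,2-diol | Oc1c(Br)cc(Cc2c(Br)c(O)c(O)c(Br)c2Br)c(Br)c1O | target

Total step count: 10 (step 5 is a one-step branch to the diene).
Longest linear sequence: 9 steps (steps 1–4 and 6–10, from veratrole).

Steps most likely to fail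

Step 6. What may go wrong: before cycloaddition occurs, the silyl enol ether units of 10 may be protodesilylated or add to the ynone in a Mukaiyama–Michael sense, or the terminal ynone may oligomerise on heating. The fallback sets out from 5 and comes back at 15. Aldehyde 5 is reduced with NaBH4 in MeOH to (2,5-dibromo-3,4-dimethoxyphenyl)methanol F1. Under acid catalysis (TfOH in 1,1,1,3,3,3-hexafluoropropan-2-ol, or AlCl3 in CH2Cl2), F1 should alkylate an excess of catechol at its 4-position. This Friedel–Crafts benzylation makes the C1–CH2 bond of ring B and gives 15, from which step 9 follows.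

Step 9. What may go wrong: loss of discrimination between the rings (bromination of the C6–H of ring A once ring B is filled), ipso attack at C1 of ring B with loss of the benzyl group, or oxidation of the catechol to an ortho-quinone or quinone methide. The fallback sets out from 13 and comes back at 16, and brominates while the carbonyl is still present. Ketone 13 with excess Br2 in AcOH (rt → 60 °C) should give (2,5-dibromo-3,4-dimethoxyphenyl)(2,3,6-tribromo-4,5-dihydroxyphenyl)methanone F2, in which the carbonyl deactivates the C6–H of ring A and excludes benzylic oxidation. The small hydride donor NaBH4 (THF–MeOH) then reduces the hindered ketone to racemic (2,5-dibromo-3,4-dimethoxyphenyl)(2,3,6-tribromo-4,5-dihydroxyphenyl)methanol F3. Et3SiH/CF3CO2H removes the hydroxyl through the benzhydryl cation to give 16, from which step 10 follows.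

Step 2. What may go wrong: the ring, carrying two bromines and two methoxy groups twisted out of conjugation, may be too poor a nucleophile for the formylation to go to completion, or TiCl4 may cleave a methyl ether. The fallback sets out from 3 and comes back at 5, and replaces electrophilic substitution by deprotonation. LDA in THF at −78 °C should remove the ring hydrogen ortho to bromine to give (2,5-dibromo-3,4-dimethoxyphenyl)lithium F4. DMF traps it as lithium (2,5-dibromo-3,4-dimethoxyphenyl)(dimethylamino)methanolate F5, and aqueous work-up releases 5, from which step 3 follows.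

Further compounds
F1 | step 6 | (2,5-dibromo-3,4-dimethoxyphenyl)methanol | COc1c(Br)cc(CO)c(Br)c1OC
F2 | step 9 | (2,5-dibromo-3,4-dimethoxyphenyl)(2,3,6-tribromo-4,5-dihydroxyphenyl)methanone | COc1c(Br)cc(C(=O)c2c(Br)c(O)c(O)c(Br)c2Br)c(Br)c1OC
F3 | step 9 | (2,5-dibromo-3,4-dimethoxyphenyl)(2,3,6-tribromo-4,5-dihydroxyphenyl)methanol (racemic) | COc1c(Br)cc(C(O)c2c(Br)c(O)c(O)c(Br)c2Br)c(Br)c1OC
F4 | step 2 | (2,5-dibromo-3,4-dimethoxyphenyl)lithium | [Li]c1cc(Br)c(OC)c(OC)c1Br
F5 | step 2 | lithium (2,5-dibromo-3,4-dimethoxyphenyl)(dimethylamino)methanolate (racemic) | [Li+].[O-]C(N(C)C)c1cc(Br)c(OC)c(OC)c1Br
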